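**Retrosynthetic overview**
- Target acid ⇐ its methyl ester by saponification.
- 1,2-Dioxolane ⇐ catalytic asymmetric [3+2] annulation of a 1,1-disubstituted alkene with an acetoacetate-derived peroxycarbenium ion under a chiral imidodiphosphorimidate (IDPi) acid; this forms C3–C4 and C5–O and sets both quaternary centres.
- Alkene ⇐ Negishi coupling of an anti-2,4-dimethylalkyl iodide with 2-bromopropene; iodide ⇐ primary alcohol.
- Alcohol ⇐ two successive zirconium-catalysed asymmetric carboaluminations of 10-phenyldec-1-ene (first stereocentre), itself from 8-bromooct-1-ene and a phenethyl Grignard reagent.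
- Ring order: the dioxolane is the only ring made, in the penultimate step; the benzene ring is bought in.

Assumption: both enantiomers of (NMI)2ZrCl2 and the IDPi acid are made by their standard preparations and not counted as steps; the IDPi enantiomer giving the (3R,5R) ring is to be established by a test on 2-methylundec-1-ene.

**Step 1**
Reactants: 1 8-bromooct-1-ene; 2 2-phenylethylmagnesium chloride
Product: 3 10-phenyldec-1-ene
Conditions: Li2CuCl4 (3 mol %), NMP, THF, 0 °C → rt
Reagents that add atoms: none
Why: Kochi-type copper-catalysed sp3–sp3 Grignard cross-coupling of a primary bromide is fast and leaves the terminal alkene untouched; no stereocentre is involved.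

**Step 2**
Reactants: 3 10-phenyldec-1-ene
Product: 6 (4R)-4-methyl-12-phenyldodec-1-ene, via alkylalane 4 (not isolated), via alkylzinc triflate 5 (not isolated)
Conditions: Me3Al (2 equiv), (−)-(NMI)2ZrCl2 [(−)-bis(1-neomenthylindenyl)zirconium dichloride] (5 mol %), (MeAlO)n (20 mol %), CH2Cl2, 0 → 23 °C; evaporate; Zn(OTf)2 (1 equiv), DMF, 70 °C; CH2=CHBr, PdCl2(DPEphos) (3 mol %), i-Bu2AlH (6 mol %), 23 °C
Reagents that add atoms: trimethylaluminium C[Al](C)C; vinyl bromide C=CBr
Why: Negishi's zirconium-catalysed asymmetric carboalumination adds Me–Al across the terminal alkene with methyl at C2 under control of the chiral zirconocene (the (−)-catalyst gives the R alane, about 75–80% ee; this is the first stereocentre), and the alane is vinylated in the same flask by zinc-mediated, palladium-catalysed Negishi coupling.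

**Step 3**
Reactants: 6 (4R)-4-methyl-12-phenyldodec-1-ene
Product: 9 (2S,4R)-2,4-dimethyl-12-phenyldodecan-1-ol, via alkylalane 7 (not isolated), via aluminium alkoxide 8 (not isolated)
Conditions: Me3Al (2 equiv), (+)-(NMI)2ZrCl2 (5 mol %), (MeAlO)n (20 mol %), CH2Cl2, 0 → 23 °C; then O2, 0 → 23 °C; dilute aqueous HCl; silica gel chromatography to remove the syn isomers
Reagents that add atoms: trimethylaluminium C[Al](C)C; dioxygen O=O
Why: a second asymmetric carboalumination with the enantiomeric catalyst sets C2 (S) anti to the existing methyl under catalyst control (expected about 5–8:1), O2 oxidises the C–Al bond with retention, and removal of the syn diastereomers raises the enantiomeric purity of the anti alcohol statistically to about 96% ee or better.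

**Step 4**
Reactants: 9 (2S,4R)-2,4-dimethyl-12-phenyldodecan-1-ol
Product: 10 (2S,4R)-1-iodo-2,4-dimethyl-12-phenyldodecane
Conditions: I2, PPh3, imidazole, CH2Cl2, 0 °C → rt
Reagents that add atoms: iodine II
Why: Appel-type iodination displaces the activated primary hydroxyl by SN2 at CH2 and does not touch the β-stereocentre.

**Step 5**
Reactants: 10 (2S,4R)-1-iodo-2,4-dimethyl-12-phenyldodecane
Product: 12 (4S,6R)-2,4,6-trimethyl-14-phenyltetradec-1-ene, via alkylzinc iodide 11 (not isolated)
Conditions: Zn dust, LiCl, THF, 40 °C; then CH2=C(CH3)Br, Pd(OAc)2 (2 mol %), SPhos (4 mol %), THF, rt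
Reagents that add atoms: 2-bromopropene CC(Br)=C
Why: zinc insertion gives a primary alkylzinc whose stereocentres are remote from the metal, and palladium-catalysed Negishi sp3–sp2 coupling with 2-bromopropene installs the 1,1-disubstituted alkene without β-hydride elimination.

**Step 6**
Reactants: 13 methyl 3-methylbut-3-enoate
Product: 15 methyl 3-methoxy-3-[(triethylsilyl)peroxy]butanoate (racemic), via methoxy hydroperoxide 14 (not isolated)
Conditions: O3, CH2Cl2/MeOH (4:1), −78 °C; N2 purge, solvent exchange to DMF at ≤ 0 °C; Et3SiCl, imidazole, 0 °C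
Reagents that add atoms: ozone [O-][O+]=O; methanol CO; chlorotriethylsilane CC[Si](Cl)(CC)CC
Why: Criegee ozonolysis of a 1,1-disubstituted alkene gives formaldehyde and the ketone carbonyl oxide, which methanol traps as the α-methoxy hydroperoxide, and O-silylation then gives the silyl peroxyketal.

**Step 7**
Reactants: 12 (4S,6R)-2,4,6-trimethyl-14-phenyltetradec-1-ene; 15 methyl 3-methoxy-3-[(triethylsilyl)peroxy]butanoate (1.5 equiv)
Product: 17 methyl 2-[(3R,5R)-3,5-dimethyl-5-[(2S,4R)-2,4-dimethyl-12-phenyldodecyl]-1,2-dioxolan-3-yl]acetate, via peroxycarbenium ion 16 (not isolated)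
Conditions: IDPi (3 mol %; enantiomer chosen for the (3R,5R) ring of 17; imidodiphosphorimidate acid from two homochiral 3,3'-bis[3,5-bis(trifluoromethyl)phenyl]-1,1'-bi-2-naphthol units, N-trifluoromethanesulfonyl on both phosphorus atoms), toluene, −60 °C
Reagents that add atoms: none
Why: Proposed new method: the confined, strongly acidic IDPi is converted in the flask into its triethylsilyl derivative, which abstracts methoxide from 15 to give peroxycarbenium ion 16 as a contact ion pair with the chiral anion; the CH2 terminus of 12 adds to one enantiotopic face of 16 (sets C3, R) and the developing tertiary cation is trapped by the silylperoxy oxygen within the same ion pair before bond rotation (sets C5, R, methyls cis because both long arms point out of the open side of the pocket), returning Et3Si+ to the anion so that silylium transfer turns the cycle over; the closest known reactions are the racemic annulation of triethylsilylperoxy ketals with alkenes promoted by stoichiometric SnCl4 and IDPi counteranion-directed additions of π-nucleophiles to oxocarbenium ions (Mukaiyama and Hosomi–Sakurai type).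

**Step 8**
Reactants: 17 methyl 2-[(3R,5R)-3,5-dimethyl-5-[(2S,4R)-2,4-dimethyl-12-phenyldodecyl]-1,2-dioxolan-3-yl]acetate
Product: 19 2-[(3R,5R)-3,5-dimethyl-5-[(2S,4R)-2,4-dimethyl-12-phenyldodecyl]-1,2-dioxolan-3-yl]acetic acid (target CNP0188135.5), via lithium carboxylate 18 (not isolated)
Conditions: LiOH·H2O (3 equiv), THF/H2O (3:1), 0 °C → rt; then dilute aqueous HCl to pH 3
Reagents that add atoms: lithium hydroxide [Li+].[OH-]
Why: saponification of an unhindered methyl ester; the fully substituted dioxolane carbons carry no hydrogen for Kornblum–DeLaMare cleavage, so the peroxide should survive cold aqueous hydroxide.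

**Compound list**
1 | 8-bromooct-1-ene | C=CCCCCCCBr | starting material
2 | 2-phenylethylmagnesium chloride | Cl[Mg]CCc1ccccc1 | starting material
3 | 10-phenyldec-1-ene | C=CCCCCCCCCc1ccccc1 | intermediate
4 | dimethyl[(2R)-2-methyl-10-phenyldecyl]alumane | C[C@H](CCCCCCCCc1ccccc1)C[Al](C)C | intermediate
5 | [(2R)-2-methyl-10-phenyldecyl]zinc trifluoromethanesulfonate | C[C@H](CCCCCCCCc1ccccc1)C[Zn]OS(=O)(=O)C(F)(F)F | intermediate
6 | (4R)-4-methyl-12-phenyldodec-1-ene | C[C@H](CCCCCCCCc1ccccc1)CC=C | intermediate
7 | [(2S,4R)-2,4-dimethyl-12-phenyldodecyl]dimethylalumane | C[C@H](CCCCCCCCc1ccccc1)C[C@H](C)C[Al](C)C | intermediate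
8 | {[(2S,4R)-2,4-dimethyl-12-phenyldodecyl]oxy}dimethoxyalumane | C[C@H](CCCCCCCCc1ccccc1)C[C@H](C)CO[Al](OC)OC | intermediate
9 | (2S,4R)-2,4-dimethyl-12-phenyldodecan-1-ol | C[C@H](CCCCCCCCc1ccccc1)C[C@H](C)CO | intermediate
10 | (2S,4R)-1-iodo-2,4-dimethyl-12-phenyldodecane | C[C@H](CCCCCCCCc1ccccc1)C[C@H](C)CI | intermediate
11 | [(2S,4R)-2,4-dimethyl-12-phenyldodecyl]zinc iodide | C[C@H](CCCCCCCCc1ccccc1)C[C@H](C)C[Zn]I | intermediate
12 | (4S,6R)-2,4,6-trimethyl-14-phenyltetradec-1-ene | C[C@H](CCCCCCCCc1ccccc1)C[C@H](C)CC(C)=C | intermediate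
13 | methyl 3-methylbut-3-enoate | COC(=O)CC(C)=C | starting material
14 | methyl 3-hydroperoxy-3-methoxybutanoate (racemic) | COC(=O)CC(C)(OC)OO | intermediate
15 | methyl 3-methoxy-3-[(triethylsilyl)peroxy]butanoate (racemic) | COC(=O)CC(C)(OC)OO[Si](CC)(CC)CC | intermediate
16 | (4-methoxy-4-oxobutan-2-ylidene)(triethylsilyloxy)oxonium, as its IDPi ion pair | COC(=O)CC(C)=[O+]O[Si](CC)(CC)CC | intermediate
17 | methyl 2-[(3R,5R)-3,5-dimethyl-5-[(2S,4R)-2,4-dimethyl-12-phenyldodecyl]-1,2-dioxolan-3-yl]acetate | C[C@H](CCCCCCCCc1ccccc1)C[C@H](C)C[C@]1(C)C[C@](C)(CC(=O)OC)OO1 | intermediate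
18 | lithium 2-[(3R,5R)-3,5-dimethyl-5-[(2S,4R)-2,4-dimethyl-12-phenyldodecyl]-1,2-dioxolan-3-yl]acetate | C[C@H](CCCCCCCCc1ccccc1)C[C@H](C)C[C@]1(C)C[C@](C)(CC(=O)[O-])OO1.[Li+] | intermediate
19 | 2-[(3R,5R)-3,5-dimethyl-5-[(2S,4R)-2,4-dimethyl-12-phenyldodecyl]-1,2-dioxolan-3-yl]acetic acid | C[C@H](CCCCCCCCc1ccccc1)C[C@H](C)C[C@]1(C)C[C@](C)(CC(=O)O)OO1 | target

**Step count**
Total: 8 steps. Longest linear sequence: 7 steps (1, 2, 3, 4, 5, 7, 8); step 6 is the side branch.

**Steps most likely to fail**

Step 7 (the new annulation) is the main risk. Ion 16 can lose a proton next to the ester to give a vinyl peroxide, the alkene can isomerise, and the side-chain centre next to the reacting carbon may work against the catalyst. The fallback uses known chemistry, sets out from 12 and comes back at 17. Cross-metathesis of 12 with methyl vinyl ketone (second-generation Hoveyda–Grubbs catalyst RuCl2(H2IMes)(=CH-C6H4-2-OiPr), CH2Cl2, 40 °C) gives the enone (3E,6S,8R)-4,6,8-trimethyl-16-phenylhexadec-3-en-2-one F1. Conjugate addition of H2O2 (aqueous H2O2, cat. LiOH, MeOH, 0 °C, as for mesityl oxide) with spontaneous ring closure gives the peroxyhemiketal 3,5-dimethyl-5-[(2S,4R)-2,4-dimethyl-12-phenyldodecyl]-1,2-dioxolan-3-ol F2, about 1:1 at C5. MeOH with cat. TsOH gives 3-methoxy-3,5-dimethyl-5-[(2S,4R)-2,4-dimethyl-12-phenyldodecyl]-1,2-dioxolane F3. TiCl4 and 1-methoxy-1-(trimethylsilyloxy)ethene in CH2Cl2 at −78 °C then add the acetate unit to the ring peroxycarbenium ion. This gives 17 as a mixture of ring stereoisomers, and the (3R,5R) isomer is isolated by preparative HPLC.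

Step 3 may give a poor anti:syn ratio, and the diastereomeric alcohols may not separate. The fallback sets out from 6, comes back at 12 and bypasses steps 3 to 5. Cross-metathesis of 6 with S-ethyl thioacrylate (same ruthenium catalyst) gives S-ethyl (2E,5R)-5-methyl-13-phenyltridec-2-enethioate F4. Copper-catalysed asymmetric conjugate addition (MeMgBr, CuBr·SMe2 1 mol %, the Josiphos enantiomer that gives the 3,5-anti product, t-BuOMe, −75 °C) gives S-ethyl (3S,5R)-3,5-dimethyl-13-phenyltridecanethioate F5, typically above 95:5. Me2CuLi in Et2O at −78 °C converts the thioester into the methyl ketone (4S,6R)-4,6-dimethyl-14-phenyltetradecan-2-one F6. Wittig methylenation (Ph3PCH3Br, KOtBu, THF) gives 12.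

Step 2 gives only moderate enantioselectivity for a plain 1-alkene, and the one-pot transmetalation and vinylation is untested on this substrate. The fallback is organocatalytic, sets out from 3 and comes back at 6. Wacker oxidation (PdCl2, CuCl, O2, DMF/H2O) gives 10-phenyldecan-2-one F7. (Z)-2-Ethoxyvinyllithium in THF at −78 °C gives the carbinol (1Z)-1-ethoxy-3-methyl-11-phenylundec-1-en-3-ol F8, which on aqueous acid in the same flask gives 3-methyl-11-phenylundec-2-enal F9 as an E/Z mixture. Iminium transfer hydrogenation with Hantzsch ester and (R)-2-tert-butyl-3-methylimidazolidin-4-one trichloroacetate (20 mol %, CHCl3, −30 °C; the enantiomer is chosen by analogy and confirmed on the first run) converges both alkene isomers to (3R)-3-methyl-11-phenylundecanal F10 in about 90% ee. Wittig methylenation gives 6.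

**Further compounds**
F1 | step 7 | (3E,6S,8R)-4,6,8-trimethyl-16-phenylhexadec-3-en-2-one | C[C@H](CCCCCCCCc1ccccc1)C[C@H](C)C/C(C)=C/C(C)=O
F2 | step 7 | 3,5-dimethyl-5-[(2S,4R)-2,4-dimethyl-12-phenyldodecyl]-1,2-dioxolan-3-ol (mixture at C3 and C5) | C[C@H](CCCCCCCCc1ccccc1)C[C@H](C)CC1(C)CC(C)(O)OO1
F3 | step 7 | 3-methoxy-3,5-dimethyl-5-[(2S,4R)-2,4-dimethyl-12-phenyldodecyl]-1,2-dioxolane (mixture at C3 and C5) | C[C@H](CCCCCCCCc1ccccc1)C[C@H](C)CC1(C)CC(C)(OC)OO1
F4 | step 3 | S-ethyl (2E,5R)-5-methyl-13-phenyltridec-2-enethioate | C[C@H](CCCCCCCCc1ccccc1)C/C=C/C(=O)SCC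
F5 | step 3 | S-ethyl (3S,5R)-3,5-dimethyl-13-phenyltridecanethioate | C[C@H](CCCCCCCCc1ccccc1)C[C@H](C)CC(=O)SCC
F6 | step 3 | (4S,6R)-4,6-dimethyl-14-phenyltetradecan-2-one | C[C@H](CCCCCCCCc1ccccc1)C[C@H](C)CC(C)=O
F7 | step 2 | 10-phenyldecan-2-one | CC(=O)CCCCCCCCc1ccccc1
F8 | step 2 | (1Z)-1-ethoxy-3-methyl-11-phenylundec-1-en-3-ol (racemic, not isolated) | CCO/C=C\C(C)(O)CCCCCCCCc1ccccc1
F9 | step 2 | 3-methyl-11-phenylundec-2-enal (E/Z mixture) | CC(CCCCCCCCc1ccccc1)=CC=O
F10 | step 2 | (3R)-3-methyl-11-phenylundecanal | C[C@H](CCCCCCCCc1ccccc1)CC=O
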